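**Strategy.** In ent-kaurane numbering, ring A (C1–C5, C10) is read as a methacrylate unit, C3 (methylene) and C4 (quaternary; methyl C18, carboxyl C19), inserted between C2 and C5, the carbon that carries carboxyl C6. The key step is a radical annulation: a primary C2 radical on a side arm of quaternary C10 adds to a methacrylate ester (C2–C3), and the resulting C4 radical closes ring A 6-exo onto a ketene dithioacetal (C5=C6), forming C4–C5 and setting C4 and C5 against C10. The precursor is open at ring A: a bicyclo[3.2.1]octanone carrying at C9 a quaternary carbon with methyl, 2-(phenylselanyl)ethyl and dithianylidene-methyl arms, unmasked from a temporary δ-lactone.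

Key step: step 11

Numbering: ent-kaurane locants are used throughout (ring A = C1–C5, C10; C6 = carboxyl carbon on C5; C7 = formyl carbon on C8; C18/C19 = methyl/carboxyl on C4; C20 = methyl on C10; bicyclo[3.2.1]octane = C8, C9, C11–C16; C17 = exocyclic methylene carbon).

Assumption: the sense of induction of the desymmetrising catalyst in step 4 is assumed as drawn (the pseudoenantiomeric amine from cinchonine would be used otherwise); 2-chloroethyl trifluoromethanesulfonate (12) is taken as a purchased reagent.

Step 1
Reactants: 1 ethyl 1,4-dioxaspiro[4.5]decane-8-carboxylate; 2 3-bromoprop-1-yne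
Product: 3 ethyl 8-(prop-2-yn-1-yl)-1,4-dioxaspiro[4.5]decane-8-carboxylate
Conditions: LiN(i-Pr)2, THF, −78 °C; then 2, −78 °C to rt
Reagents that add atoms: 3-bromoprop-1-yne, C#CCBr
Why: Ester enolate alkylation: the lithium enolate of the symmetric ester should be C-propargylated by the unhindered primary bromide, creating the future quaternary C8, which is not yet stereogenic because both ring arms are identical.

Step 2
Reactants: 3 ethyl 8-(prop-2-yn-1-yl)-1,4-dioxaspiro[4.5]decane-8-carboxylate
Product: 5 4-(hydroxymethyl)-4-(prop-2-yn-1-yl)cyclohexan-1-one, via ketal alcohol 4 (not isolated)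
Conditions: LiAlH4, THF, 0 °C; then 2 M HCl, THF, rt
Reagents that add atoms: water, O
Why: Hydride reduction of the ester to the primary alcohol (C7) followed in the same flask by acid-catalysed ketal hydrolysis, with no stereocenter formed and the remote alkyne untouched at 0 °C.

Step 3
Reactants: 5 4-(hydroxymethyl)-4-(prop-2-yn-1-yl)cyclohexan-1-one; 6 propanoyl chloride
Product: 7 [4-oxo-1-(prop-2-yn-1-yl)cyclohexyl]methyl propanoate
Conditions: Et3N, DMAP (cat.), CH2Cl2, 0 °C
Reagents that add atoms: propanoyl chloride, CCC(=O)Cl
Why: O-Acylation (nucleophilic acyl substitution) of the primary alcohol installs the propanoate that later delivers C5, C10 and C20 from the C7 oxygen.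

Step 4
Reactants: 7 [4-oxo-1-(prop-2-yn-1-yl)cyclohexyl]methyl propanoate
Product: 8 [(1R,5R)-6-methylidene-4-oxobicyclo[3.2.1]octan-1-yl]methyl propanoate
Conditions: 9-amino-9-deoxy-epi-cinchonidine (20 mol %), AgN(SO2CF3)2 (10 mol %), 2-nitrobenzoic acid (20 mol %), toluene, 40 °C
Reagents that add atoms: none
Why: Desymmetrising amine/silver co-catalysed cycloisomerisation (Conia-ene type, 5-exo-dig) of an alkyne-tethered cyclohexanone: the chiral primary amine forms the enamine at one of the two enantiotopic α-methylenes, which attacks the silver-activated axial propargyl group, so C8 and C13 are set together (their relative configuration is fixed by the bridge) and protodemetalation leaves the exocyclic C16=C17 alkene.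

Step 5
Reactants: 8 [(1R,5R)-6-methylidene-4-oxobicyclo[3.2.1]octan-1-yl]methyl propanoate
Product: 9 [(1R,5R)-6-methylidene-4-oxobicyclo[3.2.1]oct-2-en-1-yl]methyl propanoate
Conditions: IBX, 4-methoxypyridine N-oxide, DMSO, rt
Reagents that add atoms: none
Why: IBX dehydrogenation of a ketone to the enone, regiospecific for C9=C11 because the other α-carbon (C13) is a bridgehead that cannot enolise; no stereocenter is touched.

Step 6
Reactants: 9 [(1R,5R)-6-methylidene-4-oxobicyclo[3.2.1]oct-2-en-1-yl]methyl propanoate
Product: 11 tricyclic δ-lactone tert-butyldimethylsilyl enol ether (C10 epimers), via lithium enolate 10 (not isolated)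
Conditions: LiN(i-Pr)2, THF, −78 to −30 °C; then t-BuMe2SiOTf, −78 °C
Reagents that add atoms: tert-butyldimethylsilyl trifluoromethanesulfonate, CC(C)(C)[Si](C)(C)OS(=O)(=O)C(F)(F)F
Why: Intramolecular Michael addition (6-exo-trig) of the propanoate enolate, the only enolisable site, to C9: the tether from C8 and approach on the enone face opposite the two-carbon bridge should set C9 with C10 cis to C7, and the resulting C12 enolate is trapped as the silyl enol ether (the C10 epimer mixture is erased in step 7).

Step 7
Reactants: 11 tricyclic δ-lactone tert-butyldimethylsilyl enol ether (C10 epimers); 12 2-chloroethyl trifluoromethanesulfonate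
Product: 13 C10-quaternary δ-lactone (C10: methyl syn to C14 and 2-chloroethyl anti to C14)
Conditions: LiN(i-Pr)2, THF, −78 to −40 °C; then 12, −78 to −20 °C
Reagents that add atoms: 2-chloroethyl trifluoromethanesulfonate, ClCCOS(=O)(=O)C(F)(F)F
Why: Lactone enolate C-alkylation by a primary triflate: the electrophile should enter on the convex face of the cis-fused lactone, anti to the axial C14 and syn to H9, so the C1–C2 arm ends trans to C14 and C20 stays syn to it, which is the C10 configuration of the target.

Step 8
Reactants: 13 C10-quaternary δ-lactone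
Product: 14 lactol (C5 anomers)
Conditions: i-Bu2AlH (1.2 equiv), CH2Cl2, −78 °C; KNaC4H4O6 (aq)
Reagents that add atoms: none
Why: Partial reduction of a lactone to the lactol at low temperature, which masks C5 as an aldehyde while the silyl enol ether, chloride and alkene are inert; C5 is not a lasting stereocenter.

Step 9
Reactants: 14 lactol (C5 anomers); 15 2-(trimethylsilyl)-1,3-dithiane
Product: 17 keto alcohol ketene dithioacetal [C7–OH; C12=O; C10 bearing CH3, CH2CH2Cl and CH=C(SCH2CH2CH2S)], via silyl enol ether 16 (not isolated)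
Conditions: 15, n-BuLi, THF, −30 °C; then 14, −78 °C to rt; MeOH; then Bu4NF, 0 °C; NH4Cl (aq)
Reagents that add atoms: 2-(trimethylsilyl)-1,3-dithiane, C[Si](C)(C)C1SCCCS1
Why: Peterson olefination of the hydroxy-aldehyde form of the lactol gives the ketene dithioacetal C5=C6 (no alkene geometry to control) and frees C7–OH, and fluoride then cleaves the silyl enol ether to the C12 ketone so that no C11=C12 alkene remains to trap the later C2 radical.

Step 10
Reactants: 17 keto alcohol ketene dithioacetal
Product: 18 phenyl selenide (CH2CH2SePh in place of CH2CH2Cl)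
Conditions: PhSeSePh, NaBH4, EtOH, 0 °C to rt; then 17, THF, 50 °C
Reagents that add atoms: diphenyl diselenide, c1ccc(cc1)[Se][Se]c1ccccc1
Why: SN2 displacement of the primary chloride by benzeneselenolate gives a radical precursor that, unlike an iodide, cannot alkylate the nearby dithioacetal sulfur.

Step 11
Reactants: 18 phenyl selenide; 19 trimethylsilyl 2-methylprop-2-enoate
Product: 21 ring-A-closed 6-(1,3-dithian-2-yl)-7-hydroxy-12-oxo 19-acid, via trimethylsilyl ester 20 (not isolated)
Conditions: 19 (15 equiv), benzene (0.01 M in 18), 80 °C; Bu3SnH and AIBN added over 8 h; then 1 M HCl, THF, rt; KF (aq)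
Reagents that add atoms: trimethylsilyl 2-methylprop-2-enoate, C=C(C)C(=O)O[Si](C)(C)C
Why: Radical chain annulation (Giese addition followed by 6-exo-trig cyclisation, a formal [4+2] radical annulation): the stannyl radical abstracts the phenylselanyl group, the nucleophilic primary C2 radical adds to the β-carbon C3 of the methacrylate, and the electrophilic tertiary C4 radical attacks the electron-rich ketene dithioacetal at C5 to give a sulfur-stabilised C6 radical that is reduced by the stannane. Ring A closes in the 6-exo-trig mode through a chair-like transition state with the very bulky C9 substituent of C10 equatorial and C20 axial. C5 is controlled by allylic strain: C20 eclipses the alkene plane so that C6 becomes equatorial and H5 anti to C20, and this is also the thermodynamically preferred epimer once C6 is an aldehyde (step 12). C4 is controlled by avoidance of a 1,3-diaxial methyl/methyl contact with C20, which places the planar ester pseudo-axial (syn to C20) and C18 equatorial, giving the cis C19/C6 relationship. The step needs Giese addition before hydrogen transfer and cyclisation before telomerisation; this is secured by polarity matching at each stage, excess acrylate, slow stannane addition and the fact that the C2 radical can reach C5=C6 only in disfavoured 4-exo or 5-endo modes. Dilute acid finally hydrolyses the silyl ester to the free C19 acid.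

Step 12
Reactants: 21 ring-A-closed 6-(1,3-dithian-2-yl)-7-hydroxy-12-oxo 19-acid
Product: 22 6-aldehyde (7-hydroxy-6,12-dioxo 19-acid)
Conditions: PhI(OCOCF3)2, MeCN/H2O (9:1), 0 °C
Reagents that add atoms: water, O
Why: Oxidative hydrolysis of the dithioacetal with a hypervalent iodine reagent frees the C6 aldehyde without touching alcohol, acid or alkene, and the epimerisable C5 should stay (or settle) in the equatorial-formyl configuration of the target.

Step 13
Reactants: 22 6-aldehyde
Product: 23 7-hydroxy-12-oxo-6,7-seco-ent-kaur-16-ene-6,19-dioic acid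
Conditions: NaClO2, NaH2PO4, 2-methylbut-2-ene, t-BuOH/H2O, rt
Reagents that add atoms: sodium chlorite, [Na+].[O-]Cl=O
Why: Pinnick oxidation converts only the aldehyde into the C6 acid, leaving the C7 alcohol, the ketone and the scavenger-protected exocyclic alkene intact, which is why C7 is kept at the alcohol level until now.

Step 14
Reactants: 23 7-hydroxy-12-oxo-6,7-seco-ent-kaur-16-ene-6,19-dioic acid
Product: 24 (4R,5S,8R,9S,10S,13R)-7,12-dioxo-6,7-seco-kaur-16-ene-6,19-dioic acid (CNP0320711.1)
Conditions: Dess–Martin periodinane, CH2Cl2, rt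
Reagents that add atoms: none
Why: Dess–Martin oxidation of the neopentyl primary alcohol stops at the C7 aldehyde under anhydrous conditions and tolerates the free acids, the ketone and the alkene; no stereocenter is affected.

**Compound list**

1 | ethyl 1,4-dioxaspiro[4.5]decane-8-carboxylate | CCOC(=O)C1CCC2(CC1)OCCO2 | starting material
2 | 3-bromoprop-1-yne | C#CCBr | starting material
3 | ethyl 8-(prop-2-yn-1-yl)-1,4-dioxaspiro[4.5]decane-8-carboxylate | CCOC(=O)C1(CC#C)CCC2(CC1)OCCO2 | intermediate
4 | [8-(prop-2-yn-1-yl)-1,4-dioxaspiro[4.5]decan-8-yl]methanol (not isolated) | OCC1(CC#C)CCC2(CC1)OCCO2 | intermediate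
5 | 4-(hydroxymethyl)-4-(prop-2-yn-1-yl)cyclohexan-1-one | OCC1(CC#C)CCC(=O)CC1 | intermediate
6 | propanoyl chloride | CCC(=O)Cl | starting material
7 | [4-oxo-1-(prop-2-yn-1-yl)cyclohexyl]methyl propanoate | CCC(=O)OCC1(CC#C)CCC(=O)CC1 | intermediate
8 | [(1R,5R)-6-methylidene-4-oxobicyclo[3.2.1]octan-1-yl]methyl propanoate (C8, C13 as in 24) | C=C1C[C@]2(COC(=O)CC)C[C@H]1C(=O)CC2 | intermediate
9 | [(1R,5R)-6-methylidene-4-oxobicyclo[3.2.1]oct-2-en-1-yl]methyl propanoate | C=C1C[C@]2(COC(=O)CC)C[C@H]1C(=O)C=C2 | intermediate
10 | lithium C11=C12 enolate of the Michael adduct: δ-lactone C8–C7H2–O–C5(=O)–C10H(CH3)–C9 fused to the bicyclo[3.2.1]octene; C9 as in 24, C10 epimers (not isolated) | C=C1C[C@]23C[C@H]1C(O[Li])=C[C@H]2C(C)C(=O)OC3 | intermediate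
11 | the same tricyclic δ-lactone as its C12 tert-butyldimethylsilyl enol ether (C10 epimers) | C=C1C[C@]23C[C@H]1C(O[Si](C)(C)C(C)(C)C)=C[C@H]2C(C)C(=O)OC3 | intermediate
12 | 2-chloroethyl trifluoromethanesulfonate | ClCCOS(=O)(=O)C(F)(F)F | starting material
13 | C10-quaternary δ-lactone silyl enol ether (C10: CH3 syn to C14, CH2CH2Cl anti; configuration as in 24) | C=C1C[C@]23C[C@H]1C(O[Si](C)(C)C(C)(C)C)=C[C@H]2[C@](C)(CCCl)C(=O)OC3 | intermediate
14 | corresponding lactol (C5 anomers) | C=C1C[C@]23C[C@H]1C(O[Si](C)(C)C(C)(C)C)=C[C@H]2[C@](C)(CCCl)C(O)OC3 | intermediate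
15 | 2-(trimethylsilyl)-1,3-dithiane | C[Si](C)(C)C1SCCCS1 | starting material
16 | ring-opened ketene dithioacetal with C7–OH and C12 silyl enol ether (not isolated) | C=C1C[C@]2(CO)C[C@H]1C(O[Si](C)(C)C(C)(C)C)=C[C@H]2[C@](C)(CCCl)C=C1SCCCS1 | intermediate
17 | keto alcohol ketene dithioacetal: 8-(hydroxymethyl)-16-methylidene-12-oxo bicycle with C9 bearing C10[CH3][CH2CH2Cl][CH=C(SCH2CH2CH2S)] | C=C1C[C@]2(CO)C[C@H]1C(=O)C[C@H]2[C@](C)(CCCl)C=C1SCCCS1 | intermediate
18 | phenyl selenide analogue of 17 (CH2CH2SePh) | C=C1C[C@]2(CO)C[C@H]1C(=O)C[C@H]2[C@](C)(CC[Se]c1ccccc1)C=C1SCCCS1 | intermediate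
19 | trimethylsilyl 2-methylprop-2-enoate | C=C(C)C(=O)O[Si](C)(C)C | starting material
20 | trimethylsilyl ester of 21 (not isolated) | C=C1C[C@]2(CO)C[C@H]1C(=O)C[C@H]2[C@]1(C)CCC[C@@](C)(C(=O)O[Si](C)(C)C)[C@H]1C1SCCCS1 | intermediate
21 | 6-(1,3-dithian-2-yl)-7-hydroxy-12-oxo-6,7-seco-ent-kaur-16-en-19-oic acid (ring A closed; 4R,5S,10S) | C=C1C[C@]2(CO)C[C@H]1C(=O)C[C@H]2[C@]1(C)CCC[C@@](C)(C(=O)O)[C@H]1C1SCCCS1 | intermediate
22 | 7-hydroxy-6,12-dioxo-6,7-seco-ent-kaur-16-en-19-oic acid (6-aldehyde) | C=C1C[C@]2(CO)C[C@H]1C(=O)C[C@H]2[C@]1(C)CCC[C@@](C)(C(=O)O)[C@H]1C=O | intermediate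
23 | 7-hydroxy-12-oxo-6,7-seco-ent-kaur-16-ene-6,19-dioic acid | C=C1C[C@]2(CO)C[C@H]1C(=O)C[C@H]2[C@]1(C)CCC[C@@](C)(C(=O)O)[C@H]1C(=O)O | intermediate
24 | (4R,5S,8R,9S,10S,13R)-7,12-dioxo-6,7-seco-kaur-16-ene-6,19-dioic acid (CNP0320711.1) | C=C1C[C@]2(C=O)C[C@H]1C(=O)C[C@H]2[C@]1(C)CCC[C@@](C)(C(=O)O)[C@H]1C(=O)O | target

**Totals.** Total step count: 14. Longest linear sequence: 14 steps (from 1; compounds 2, 6, 12, 15 and 19 are purchased).

**Steps most likely to fail, with fallbacks**

Step 11 (key step). The C2 radical may be reduced by the stannane before it meets the acrylate. The hindered tertiary C4 radical may fail to close onto C5, which lies between two quaternary carbons, so that open-chain adduct or telomers form. The face selectivity at C4 may be poor. The fallback replaces the radical ring closure by a radical–polar crossover in which an enolate closes the ring. It sets out from 17. One equivalent of mCPBA (CH2Cl2, −78 °C) should oxidise the ketene dithioacetal to the 2-alkylidene-1,3-dithiane 1-oxide F1, a Michael acceptor at C5. Chloride–iodide exchange (NaI, acetone, rt) should then give the iodide F2, to be used at once. Under photoredox conditions (4CzIPN, i-Pr2NEt, 19, MeCN, blue light) halogen-atom transfer should give the C2 radical, which adds to 19. The C4 radical is reduced to the ester enolate, which closes ring A by 6-exo-trig Michael addition to C5 and gives the silyl ester F3 (not isolated). Aqueous work-up should give the sulfoxide acid F4. Dilute HCl in THF should hydrolyse the dithioacetal S-oxide to aldehyde 22, where the route is rejoined.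

Step 4. Discrimination between the two enantiotopic α-methylenes may be low, or enamine formation with the hindered ketone may be slow. The fallback replaces asymmetric catalysis by a covalent auxiliary and separation of diastereomers. It sets out from 5, which is acylated with (S)-2-methoxy-2-phenylacetic acid (DCC, DMAP) to the ester F5. Cyclisation with achiral pyrrolidine/Cu(OTf)2/PPh3 should give two bicyclic diastereomers, from which the (1R,5R) isomer F6 is separated by chromatography or crystallisation. Methanolysis (K2CO3, MeOH) should give the enantiopure keto alcohol F7, and acylation with 6 (Et3N, DMAP) returns to 8.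

Step 9. The bulky silylated dithianyl anion may fail to add to the α-quaternary aldehyde, which is present only in small amount beside the lactolate, so that lactol is recovered. The fallback replaces the Peterson reaction by addition followed by a separate elimination. It sets out from 14, to which the smaller 2-lithio-1,3-dithiane is added to give the diol F8. Trifluoroacetic anhydride and pyridine should give the bis(trifluoroacetate) F9. DBU should then eliminate the secondary ester towards the acidic dithiane C–H, and mild methanolysis of the primary trifluoroacetate (NaHCO3, MeOH) gives 16, which is desilylated as in step 9 to 17.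

**Further compounds**

F1 | step 11 | 1-oxide of the ketene dithioacetal 17 (chloride; sulfoxide epimers) | C=C1C[C@]2(CO)C[C@H]1C(=O)C[C@H]2[C@](C)(CCCl)C=C1SCCCS1=O
F2 | step 11 | corresponding iodide (CH2CH2I) | C=C1C[C@]2(CO)C[C@H]1C(=O)C[C@H]2[C@](C)(CCI)C=C1SCCCS1=O
F3 | step 11 | trimethylsilyl ester of the ring-A-closed dithiane 1-oxide (not isolated) | C=C1C[C@]2(CO)C[C@H]1C(=O)C[C@H]2[C@]1(C)CCC[C@@](C)(C(=O)O[Si](C)(C)C)[C@H]1C1SCCCS1=O
F4 | step 11 | ring-A-closed 6-(1-oxido-1,3-dithian-2-yl)-7-hydroxy-12-oxo 19-acid | C=C1C[C@]2(CO)C[C@H]1C(=O)C[C@H]2[C@]1(C)CCC[C@@](C)(C(=O)O)[C@H]1C1SCCCS1=O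
F5 | step 4 | [4-oxo-1-(prop-2-yn-1-yl)cyclohexyl]methyl (S)-2-methoxy-2-phenylacetate | CO[C@H](C(=O)OCC1(CC#C)CCC(=O)CC1)c1ccccc1
F6 | step 4 | [(1R,5R)-6-methylidene-4-oxobicyclo[3.2.1]octan-1-yl]methyl (S)-2-methoxy-2-phenylacetate | C=C1C[C@]2(COC(=O)[C@@H](OC)c3ccccc3)C[C@H]1C(=O)CC2
F7 | step 4 | (1R,5R)-5-(hydroxymethyl)-7-methylidenebicyclo[3.2.1]octan-2-one | C=C1C[C@]2(CO)C[C@H]1C(=O)CC2
F8 | step 9 | diol from addition of 2-lithio-1,3-dithiane to 14 (C5 carbinol epimers) | C=C1C[C@]2(CO)C[C@H]1C(O[Si](C)(C)C(C)(C)C)=C[C@H]2[C@](C)(CCCl)C(O)C1SCCCS1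
F9 | step 9 | bis(trifluoroacetate) of F8 | C=C1C[C@]2(COC(=O)C(F)(F)F)C[C@H]1C(O[Si](C)(C)C(C)(C)C)=C[C@H]2[C@](C)(CCCl)C(OC(=O)C(F)(F)F)C1SCCCS1
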